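Ring A is closed by treating the oxygen-bearing C3 as a latent ester carbon and its neighbour C2 as the inner carbon of an allyl group on C10. Ring-closing metathesis of the C3 methyl enol ether forms the C2–C3 bond, and hydrolysis gives the 3-ketone. The metathesis precursor comes from an Ireland–Claisen rearrangement that relays one reagent-set carbinol (future C9) to the quaternary C5 and to C4 and leaves a C9=C10 alkene. Through this alkene ring B is oxidised (allylic oxidation, Li/NH3, Rubottom oxidation, α-alkenylation, hindered hydride) to the 7-isopropenyl-8,9-diol. The bis-(Z)-enoate arm is installed as a bis-ynoate and semihydrogenated last.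

Key step: step 6

Remark: bicyclic compounds carry eremophilane locants (C1–C10 decalin, C15 on C4, C14 on C5, isopropenyl C11–C13 on C7), β being the face of the C5 methyl and α the opposite face; (S)-pent-1-yn-3-ol is assumed to be purchasable in enantiopure form.

Step 1
Reactants: 1 ethyl 2-methyl-4-oxocyclohex-2-ene-1-carboxylate (Hagemann's ester, racemic)
Product: 3 3-methyl-2-(prop-2-en-1-yl)cyclohex-2-en-1-one, via alkylated keto ester 2 (not isolated)
Conditions: NaOEt, EtOH, allyl bromide, reflux; then KOH, H2O/EtOH, reflux; then HCl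
Reagents that add atoms: allyl bromide, C=CCBr
Why: Alkylation of the extended enolate of the vinylogous β-keto ester at C3, then saponification and decarboxylation of the vinylogous β-keto acid (Hagemann ester sequence), should give the 2-allyl enone and erase the racemic stereocenter of 1.

Step 2
Reactants: 3 3-methyl-2-(prop-2-en-1-yl)cyclohex-2-en-1-one
Product: 4 (1R)-3-methyl-2-(prop-2-en-1-yl)cyclohex-2-en-1-ol
Conditions: (S)-2-methyl-CBS-oxazaborolidine (15 mol%), catecholborane, toluene, −78 °C
Reagents that add atoms: none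
Why: Corey–Bakshi–Shibata reduction, in which the oxazaborolidine–borane complex binds the carbonyl anti to the larger alkenyl flank and should deliver hydride to give the (R)-carbinol (future C9), catecholborane at −78 °C sparing the allyl group from hydroboration.

Step 3
Reactants: 4 (1R)-3-methyl-2-(prop-2-en-1-yl)cyclohex-2-en-1-ol
Product: 5 (1R)-3-methyl-2-(prop-2-en-1-yl)cyclohex-2-en-1-yl propanoate
Conditions: propanoyl chloride, pyridine, DMAP (cat.), CH2Cl2, 0 °C
Reagents that add atoms: propanoyl chloride, CCC(=O)Cl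
Why: DMAP-catalysed O-acylation of the allylic alcohol, with the carbinol configuration retained because the C–O bond is not touched.

Step 4
Reactants: 5 (1R)-3-methyl-2-(prop-2-en-1-yl)cyclohex-2-en-1-yl propanoate
Product: 8 methyl (2R)-2-[(1R)-1-methyl-2-(prop-2-en-1-yl)cyclohex-2-en-1-yl]propanoate, via silyl ketene acetal 6 (not isolated), via carboxylic acid 7 (not isolated)
Conditions: LiN(i-Pr)2, THF, −78 °C; Me3SiCl, −78 → 65 °C; 1 M HCl; then Me3SiCHN2, MeOH/toluene, rt
Reagents that add atoms: chlorotrimethylsilane, C[Si](C)(C)Cl (silicon of 6 only); trimethylsilyldiazomethane, C[Si](C)(C)C=[N+]=[N-]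
Why: Ireland–Claisen rearrangement, in which kinetic enolisation in THF gives the (E)-silyl ketene acetal (methyl cis to the allylic oxygen) whose suprafacial [3,3] shift through a chair-like transition state carries the C9 configuration to the quaternary C5 and sets C4 (the boat alternative would force that methyl over the ring), after which Me3SiCHN2 esterifies the acid.

Step 5
Reactants: 8 methyl (2R)-2-[(1R)-1-methyl-2-(prop-2-en-1-yl)cyclohex-2-en-1-yl]propanoate
Product: 9 (6R)-6-[(2R)-3-methoxybut-3-en-2-yl]-6-methyl-1-(prop-2-en-1-yl)cyclohex-1-ene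
Conditions: Cp2TiMe2 (dimethyltitanocene), toluene, 70 °C, dark
Reagents that add atoms: dimethyltitanocene, C[Ti](C)(C1C=CC=C1)C1C=CC=C1
Why: Petasis methylenation, in which the thermally generated titanium methylidene olefinates the ester carbonyl to the methyl enol ether without base, so the C4 stereocenter α to the ester should not epimerise.

Step 6
Reactants: 9 (6R)-6-[(2R)-3-methoxybut-3-en-2-yl]-6-methyl-1-(prop-2-en-1-yl)cyclohex-1-ene
Product: 11 4β,5β-dimethyl-11,12,13-trinoreremophil-9-en-3-one, via cyclic enol ether 10 (not isolated)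
Conditions: second-generation Grubbs catalyst RuCl2(=CHPh)(PCy3)(H2IMes) (5 mol%), toluene, 70 °C; then 0.5 M HCl, THF, 0 °C
Reagents that add atoms: water, O
Why: The ruthenium benzylidene exchanges onto the monosubstituted allyl terminus on C10, the new alkylidene adds across the 1,1-disubstituted enol ether C3(OMe)=CH2 in a [2+2]/retro-[2+2] sequence that expels ethene and forges C2=C3, and mild acid hydrolysis of the 3-methoxy-2-ene then unveils the C3 ketone with its oxygen taken from water. The closest known reaction type is ring-closing metathesis of acyclic enol ethers to carbocyclic enol ethers, preceded by ester methylenation. Ring A closes as a six-membered ring through a metallacyclobutane, driven by loss of ethene and the strain-free cyclohexene. No new stereocenter is formed; C4 and C5 enter with the configuration fixed in step 4, and the cold, dilute hydrolysis is chosen so that C4, now α to a ketone, is not enolised. The step needs chemoselectivity among three alkenes, which the substrate secures because the trisubstituted C9=C10 ring alkene is too hindered to enter the cycle and initiation at the allyl group avoids parking the catalyst as an alkoxycarbene.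

Step 7
Reactants: 11 4β,5β-dimethyl-11,12,13-trinoreremophil-9-en-3-one
Product: 12 4β,5β-dimethyl-11,12,13-trinoreremophil-9-ene-3,8-dione
Conditions: CrO3, 3,5-dimethylpyrazole, CH2Cl2, −20 °C
Reagents that add atoms: chromium trioxide, O=[Cr](=O)=O
Why: Allylic oxidation with the CrO3–3,5-dimethylpyrazole complex, in which hydrogen abstraction at C8 gives the allyl radical with a tertiary terminus at C10 (abstraction at C1 would give a less substituted one) and oxygen is taken up at the unhindered C8 end, the regiochemistry of 5-ene to 7-oxo steroid oxidations.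

Step 8
Reactants: 12 4β,5β-dimethyl-11,12,13-trinoreremophil-9-ene-3,8-dione
Product: 14 3α,8-bis(triethylsilyloxy)-11,12,13-trinoreremophil-8-ene (10αH), via dilithium enolate alkoxide 13 (not isolated)
Conditions: Li (4.4 equiv), t-BuOH (2.0 equiv), NH3/THF, −78 °C; isoprene; NH3 evaporated; Et3SiCl, Et3N, THF, −78 → 0 °C
Reagents that add atoms: lithium, [Li] (in 13 only); chlorotriethylsilane, CC[Si](Cl)(CC)CC
Why: Dissolving-metal (Birch-type) reduction, in which the enone is protonated axially at C10 to give the trans-fused 10α-H lithium Δ8-enolate regiospecifically while the C3 ketone goes to the thermodynamically preferred equatorial 3α-alkoxide, and exactly two equivalents of t-BuOH leave no proton source to quench the enolate before both oxygens are silylated.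

Step 9
Reactants: 14 3α,8-bis(triethylsilyloxy)-11,12,13-trinoreremophil-8-ene (10αH)
Product: 16 3α,9α-bis(triethylsilyloxy)-11,12,13-trinoreremophilan-8-one (10αH), via silyloxy epoxide 15 (not isolated)
Conditions: mCPBA, NaHCO3, CH2Cl2, −20 °C → rt
Reagents that add atoms: 3-chloroperoxybenzoic acid, OOC(=O)c1cccc(Cl)c1
Why: Rubottom oxidation, in which the peracid should epoxidise the silyl enol ether from the α-face, opposite the axial C5 methyl that is 1,3-diaxial to C9 on the β-face, and 1,4-silyl migration of the silyloxy epoxide gives the equatorial 9α-silyloxy ketone.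

Step 10
Reactants: 16 3α,9α-bis(triethylsilyloxy)-11,12,13-trinoreremophilan-8-one (10αH)
Product: 17 3α,9α-bis(triethylsilyloxy)eremophil-11-en-8-one (7α-isopropenyl, 10αH)
Conditions: Pd2(dba)3 (2.5 mol%), P(t-Bu)3·HBF4 (6 mol%), LiN(SiMe3)2 (2.2 equiv), 2-bromopropene, toluene, 25–45 °C; AcOH quench at −78 °C
Reagents that add atoms: 2-bromopropene, CC(Br)=C
Why: Palladium-catalysed ketone α-alkenylation, in which enolisation can only go toward C7 (C9 carries the silyloxy group), the excess base holds the product as its dienolate, and kinetic α-protonation should return the β,γ-unsaturated ketone with the isopropenyl group equatorial (7α), which is also the thermodynamic epimer.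

Step 11
Reactants: 17 3α,9α-bis(triethylsilyloxy)eremophil-11-en-8-one (7α-isopropenyl, 10αH)
Product: 18 3α,9α-bis(triethylsilyloxy)eremophil-11-en-8α-ol
Conditions: LiBH(s-Bu)3, THF, −78 °C; then H2O
Reagents that add atoms: none
Why: Hindered trialkylborohydride reduction, in which equatorial hydride delivery to the ketone flanked by two equatorial substituents should give the axial 8α-alcohol, cis to both the 9α-oxygen and the 7α-isopropenyl group.

Step 12
Reactants: 18 3α,9α-bis(triethylsilyloxy)eremophil-11-en-8α-ol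
Product: 20 8α,9α-(isopropylidenedioxy)eremophil-11-en-3α-ol, via triol 19 (not isolated)
Conditions: camphorsulfonic acid (cat.), MeOH, 0 °C → rt; concentrate; 2,2-dimethoxypropane, acetone, rt; Et3N
Reagents that add atoms: 2,2-dimethoxypropane, COC(C)(C)OC
Why: Acid methanolysis removes both triethylsilyl ethers and thermodynamic acetalisation engages only the cis-8α,9α-diol as a 1,3-dioxolane, leaving the isolated 3α-hydroxyl free.

Step 13
Reactants: 21 (S)-pent-1-yn-3-ol
Product: 23 (S)-4-hydroxyhex-2-ynoic acid, via dilithium alkynide alkoxide 22 (not isolated)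
Conditions: n-BuLi (2.2 equiv), THF, −78 °C; CO2 (gas), −78 → 0 °C; 1 M HCl
Reagents that add atoms: n-butyllithium, [Li]CCCC (lithium of 22 only); carbon dioxide, O=C=O
Why: Alkynide carboxylation, in which the dianion is carboxylated at the acetylide carbon by CO2 without touching the carbinol stereocenter.

Step 14
Reactants: 23 (S)-4-hydroxyhex-2-ynoic acid; 24 hex-2-ynoic acid
Product: 26 (S)-4-(hex-2-ynoyloxy)hex-2-ynoic acid, via hex-2-ynoyl chloride 25 (not isolated)
Conditions: 24 (2.2 equiv), (COCl)2, DMF (cat.), CH2Cl2, 0 °C → rt; then 23, pyridine, CH2Cl2, 0 °C; then aq. NaHCO3/THF; 1 M HCl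
Reagents that add atoms: oxalyl chloride, O=C(Cl)C(=O)Cl (chlorine of 25 only)
Why: Acid chloride acylation of the secondary propargylic alcohol, with the mixed anhydride formed at the free carboxyl group cleaved again in the bicarbonate treatment and the stereocenter not involved.

Step 15
Reactants: 20 8α,9α-(isopropylidenedioxy)eremophil-11-en-3α-ol; 26 (S)-4-(hex-2-ynoyloxy)hex-2-ynoic acid
Product: 27 8α,9α-(isopropylidenedioxy)eremophil-11-en-3α-yl (4S)-4-(hex-2-ynoyloxy)hex-2-ynoate
Conditions: N,N'-diisopropylcarbodiimide, DMAP (cat.), CH2Cl2, 0 °C → rt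
Reagents that add atoms: none
Why: Steglich esterification of the equatorial 3α-alcohol, the only free hydroxyl, with retention at C3 and at the side-chain stereocenter.

Step 16
Reactants: 27 8α,9α-(isopropylidenedioxy)eremophil-11-en-3α-yl (4S)-4-(hex-2-ynoyloxy)hex-2-ynoate
Product: 28 8α,9α-(isopropylidenedioxy)eremophil-11-en-3α-yl (2Z,4S)-4-[(2Z)-hex-2-enoyloxy]hex-2-enoate
Conditions: H2 (1 atm), Pd/CaCO3 poisoned with Pb(OAc)2, quinoline, EtOAc, 0 °C → rt, stopped at 2 equiv H2
Reagents that add atoms: none
Why: Lindlar semihydrogenation, in which syn delivery of hydrogen to each ynoate should give both (Z)-enoates, the alkynes binding the poisoned surface far more strongly than the 1,1-disubstituted isopropenyl alkene.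

Step 17
Reactants: 28 8α,9α-(isopropylidenedioxy)eremophil-11-en-3α-yl (2Z,4S)-4-[(2Z)-hex-2-enoyloxy]hex-2-enoate
Product: 29 8α,9α-dihydroxyeremophil-11-en-3α-yl (2Z,4S)-4-[(2Z)-hex-2-enoyloxy]hex-2-enoate (CNP0271544.1)
Conditions: AcOH/H2O (4:1), 40 °C
Reagents that add atoms: none
Why: Acid-catalysed acetal hydrolysis should release the cis-8α,9α-diol under conditions too mild to cleave the esters, isomerise the (Z)-enoates or hydrate the isopropenyl group.

Compound list
1 | ethyl 2-methyl-4-oxocyclohex-2-ene-1-carboxylate (Hagemann's ester) | CCOC(=O)C1CCC(=O)C=C1C | starting material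
2 | ethyl 2-methyl-4-oxo-3-(prop-2-en-1-yl)cyclohex-2-ene-1-carboxylate (alkylated keto ester) | CCOC(=O)C1CCC(=O)C(CC=C)=C1C | intermediate
3 | 3-methyl-2-(prop-2-en-1-yl)cyclohex-2-en-1-one | C=CCC1=C(C)CCCC1=O | intermediate
4 | (1R)-3-methyl-2-(prop-2-en-1-yl)cyclohex-2-en-1-ol | O[C@H]1C(CC=C)=C(C)CCC1 | intermediate
5 | (1R)-3-methyl-2-(prop-2-en-1-yl)cyclohex-2-en-1-yl propanoate | CCC(=O)O[C@H]1C(CC=C)=C(C)CCC1 | intermediate
6 | (E)-trimethylsilyl ketene acetal of 5 (silyl ketene acetal) | C/C=C(/O[Si](C)(C)C)O[C@H]1C(CC=C)=C(C)CCC1 | intermediate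
7 | (2R)-2-[(1R)-1-methyl-2-(prop-2-en-1-yl)cyclohex-2-en-1-yl]propanoic acid (carboxylic acid) | C=CCC1=CCCC[C@]1(C)[C@@H](C)C(=O)O | intermediate
8 | methyl (2R)-2-[(1R)-1-methyl-2-(prop-2-en-1-yl)cyclohex-2-en-1-yl]propanoate | C=CCC1=CCCC[C@]1(C)[C@@H](C)C(=O)OC | intermediate
9 | (6R)-6-[(2R)-3-methoxybut-3-en-2-yl]-6-methyl-1-(prop-2-en-1-yl)cyclohex-1-ene | C=CCC1=CCCC[C@]1(C)[C@@H](C)C(=C)OC | intermediate
10 | 3-methoxy-4β,5β-dimethyl-11,12,13-trinoreremophila-2,9-diene (cyclic enol ether) | C1CCC=C2CC=C(OC)[C@H](C)[C@@]12C | intermediate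
11 | 4β,5β-dimethyl-11,12,13-trinoreremophil-9-en-3-one | C1CCC=C2CCC(=O)[C@H](C)[C@@]12C | intermediate
12 | 4β,5β-dimethyl-11,12,13-trinoreremophil-9-ene-3,8-dione | C1CC(=O)C=C2CCC(=O)[C@H](C)[C@@]12C | intermediate
13 | dilithium 3α-alkoxide 8-enolate of 10αH-11,12,13-trinoreremophil-8-ene (dilithium enolate alkoxide) | C1C[C@]2(C)[C@@H](C)[C@H](O[Li])CC[C@H]2C=C1O[Li] | intermediate
14 | 3α,8-bis(triethylsilyloxy)-11,12,13-trinoreremophil-8-ene (10αH) | C1C[C@]2(C)[C@@H](C)[C@H](O[Si](CC)(CC)CC)CC[C@H]2C=C1O[Si](CC)(CC)CC | intermediate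
15 | 8α,9α-epoxy-3α,8β-bis(triethylsilyloxy)-11,12,13-trinoreremophilane (silyloxy epoxide) | C1C[C@]2(C)[C@@H](C)[C@H](O[Si](CC)(CC)CC)CC[C@H]2[C@@H]3O[C@]13O[Si](CC)(CC)CC | intermediate
16 | 3α,9α-bis(triethylsilyloxy)-11,12,13-trinoreremophilan-8-one (10αH) | C1C[C@]2(C)[C@@H](C)[C@H](O[Si](CC)(CC)CC)CC[C@H]2[C@H](O[Si](CC)(CC)CC)C1=O | intermediate
17 | 3α,9α-bis(triethylsilyloxy)eremophil-11-en-8-one (7α-isopropenyl, 10αH) | C=C(C)[C@@H]1C[C@]2(C)[C@@H](C)[C@H](O[Si](CC)(CC)CC)CC[C@H]2[C@H](O[Si](CC)(CC)CC)C1=O | intermediate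
18 | 3α,9α-bis(triethylsilyloxy)eremophil-11-en-8α-ol | C=C(C)[C@@H]1C[C@]2(C)[C@@H](C)[C@H](O[Si](CC)(CC)CC)CC[C@H]2[C@H](O[Si](CC)(CC)CC)[C@@H]1O | intermediate
19 | eremophil-11-ene-3α,8α,9α-triol (triol) | C=C(C)[C@@H]1C[C@]2(C)[C@@H](C)[C@H](O)CC[C@H]2[C@H](O)[C@@H]1O | intermediate
20 | 8α,9α-(isopropylidenedioxy)eremophil-11-en-3α-ol | C=C(C)[C@@H]1C[C@]2(C)[C@@H](C)[C@H](O)CC[C@H]2[C@@H]3OC(C)(C)O[C@H]13 | intermediate
21 | (S)-pent-1-yn-3-ol | C#C[C@H](CC)O | starting material
22 | dilithium salt of (S)-pent-1-yn-3-ol (dilithium alkynide alkoxide) | [Li]C#C[C@H](CC)O[Li] | intermediate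
23 | (S)-4-hydroxyhex-2-ynoic acid | OC(=O)C#C[C@H](CC)O | intermediate
24 | hex-2-ynoic acid | CCCC#CC(=O)O | starting material
25 | hex-2-ynoyl chloride | CCCC#CC(=O)Cl | intermediate
26 | (S)-4-(hex-2-ynoyloxy)hex-2-ynoic acid | OC(=O)C#C[C@H](CC)OC(=O)C#CCCC | intermediate
27 | 8α,9α-(isopropylidenedioxy)eremophil-11-en-3α-yl (4S)-4-(hex-2-ynoyloxy)hex-2-ynoate | C=C(C)[C@@H]1C[C@]2(C)[C@@H](C)[C@H](OC(=O)C#C[C@H](CC)OC(=O)C#CCCC)CC[C@H]2[C@@H]3OC(C)(C)O[C@H]13 | intermediate
28 | 8α,9α-(isopropylidenedioxy)eremophil-11-en-3α-yl (2Z,4S)-4-[(2Z)-hex-2-enoyloxy]hex-2-enoate | C=C(C)[C@@H]1C[C@]2(C)[C@@H](C)[C@H](OC(=O)/C=C\[C@H](CC)OC(=O)/C=C\CCC)CC[C@H]2[C@@H]3OC(C)(C)O[C@H]13 | intermediate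
29 | 8α,9α-dihydroxyeremophil-11-en-3α-yl (2Z,4S)-4-[(2Z)-hex-2-enoyloxy]hex-2-enoate (CNP0271544.1) | C=C(C)[C@@H]1C[C@]2(C)[C@@H](C)[C@H](OC(=O)/C=C\[C@H](CC)OC(=O)/C=C\CCC)CC[C@H]2[C@H](O)[C@@H]1O | target

Total step count: 17. Longest linear sequence: 15 steps (steps 1–12, then 15–17); the side-chain acid 26 is made in two further steps (13–14).

Steps most likely to fail

Step 4. The chair preference in the sigmatropic shift may erode (a competing boat-like array, or partial formation of the other ketene acetal geometry), so that material epimeric at C4 is carried forward. The fallback sets out from alcohol 20, obtained as the C4 epimer mixture. Dess–Martin oxidation should give the 3-ketone acetonide F1, in which C4 is α to the carbonyl of a trans-decalin. Equilibration with NaOMe in MeOH should then favour the equatorial 4β-methyl epimer, because an axial methyl would meet the axial hydrogens at C2 and C10. Reduction with Li in NH3/MeOH returns the equatorial 3α-alcohol, and the route is rejoined at 20.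

Step 8. The proton inventory may not hold, leading either to protonation and over-reduction of the C8 enolate or to incomplete reduction of the C3 ketone. The fallback sets out from ketone 11 and separates the two reductions. Li in NH3/MeOH should give the equatorial alcohol 4β,5β-dimethyl-11,12,13-trinoreremophil-9-en-3α-ol F2. Silylation (Et3SiCl, imidazole) gives the silyl ether F3. Allylic oxidation with CrO3–3,5-dimethylpyrazole gives the enone F4. Reduction of the enone alone (Li 2.2 equiv, t-BuOH 1.0 equiv, NH3/THF) and trapping with Et3SiCl rejoins the route at 14.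

Step 10. Slow coupling at the hindered enolate, or base-mediated migration of the new double bond into conjugation, may consume the α-isopropenyl ketone. The fallback sets out from ketone 16. Aldol addition of its C7 lithium enolate (LiN(i-Pr)2, THF, −78 °C) to acetone gives the tertiary aldol F5. Dehydration (MsCl, Et3N, then DBU) is allowed to run to the conjugated isopropylidene ketone F6. Deconjugation by γ-deprotonation with LiN(i-Pr)2 and kinetic α-protonation with AcOH at −78 °C rejoins the route at 17.

Further compounds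
F1 | step 4 | 8α,9α-(isopropylidenedioxy)eremophil-11-en-3-one | C=C(C)[C@@H]1C[C@]2(C)[C@@H](C)C(=O)CC[C@H]2[C@@H]3OC(C)(C)O[C@H]13
F2 | step 8 | 4β,5β-dimethyl-11,12,13-trinoreremophil-9-en-3α-ol | C1CCC=C2CC[C@@H](O)[C@H](C)[C@@]12C
F3 | step 8 | 3α-(triethylsilyloxy)-4β,5β-dimethyl-11,12,13-trinoreremophil-9-ene | C1CCC=C2CC[C@@H](O[Si](CC)(CC)CC)[C@H](C)[C@@]12C
F4 | step 8 | 3α-(triethylsilyloxy)-4β,5β-dimethyl-11,12,13-trinoreremophil-9-en-8-one | C1CC(=O)C=C2CC[C@@H](O[Si](CC)(CC)CC)[C@H](C)[C@@]12C
F5 | step 10 | 11-hydroxy-3α,9α-bis(triethylsilyloxy)eremophilan-8-one (7α-substituent, 10αH) | CC(C)(O)[C@@H]1C[C@]2(C)[C@@H](C)[C@H](O[Si](CC)(CC)CC)CC[C@H]2[C@H](O[Si](CC)(CC)CC)C1=O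
F6 | step 10 | 3α,9α-bis(triethylsilyloxy)eremophil-7(11)-en-8-one (10αH) | CC(C)=C1C[C@]2(C)[C@@H](C)[C@H](O[Si](CC)(CC)CC)CC[C@H]2[C@H](O[Si](CC)(CC)CC)C1=O
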